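**Retrosynthetic overview**
1. Target 29 ⇐ its isomer, bridged hydroxy lactone 26: the spiro-oxirane C18–O bond is made last, the C11 alkoxide displacing the lactone carboxylate (new step).
2. 12-membered ring ⇐ intramolecular B-alkyl Suzuki coupling (C7–C8); both Z alkenes come from α-iodoethylidene Wittig / B-alkyl Suzuki pairs.
3. Cyclohexane ⇐ lactone-enolate opening of a vinyl oxirane (C15–C10), then acyl shift to the bridged lactone; the oxirane (C11–O, C10) comes from Sharpless asymmetric epoxidation, the stereo-defining C–O bond formation.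
4. Dienol 13 ⇐ B-alkyl Suzuki coupling of vinyl lactone 6 with iodo-dienol 11; 6 ⇐ Rh-catalysed asymmetric vinylation of 5,6-dihydro-2H-pyran-2-one, then α-alkylation.
5. Ring order: δ-lactone (bought) → oxirane → cyclohexane with bridged lactone → 12-membered carbocycle → spiro-oxirane.

Assumption: the SMILES is read literally, i.e. ring alkenes 2Z,6Z (ring carbons cis), the C14 and C10 bridge bonds trans on the cyclohexane, configuration 10R,11S,14R,15S.

Locants: C15 = quaternary acid carbon; C14, C10 = its ring CH neighbours; C11 = oxirane ring carbon; C18 = oxirane CH2; C12, C13 = ring CH2; C1–C9 = bridge from C14 to C10 (C2=C3, C6=C7); C16–C20 = 4-methylpent-3-enyl chain; β = ring face carrying the C15 carboxyl carbon.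

**Route**

Step 1
Reactants: 1 5,6-dihydro-2H-pyran-2-one; 2 potassium ethenyltrifluoroborate
Product: 3 (4R)-4-ethenyloxan-2-one
Conditions: [Rh(cod)2]BF4 (3 mol %), (R)-BINAP (3.3 mol %), PhMe/H2O 10:1, 105 °C
Reagents that add atoms: none
Why: Rhodium-catalysed asymmetric 1,4-addition (Hayashi–Miyaura type) of the alkenylboron reagent to the cyclic enoate, in which the (R)-BINAP complex selects one enantioface and so sets C14 (4R here), the only centre not relayed from another.

Step 2
Reactants: 3 (4R)-4-ethenyloxan-2-one; 4 5-bromo-2-methylpent-2-ene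
Product: 6 (3S,4S)-4-ethenyl-3-(4-methylpent-3-en-1-yl)oxan-2-one, via lithium enolate 5 (not isolated)
Conditions: LiN(iPr)2 (1.1 equiv), THF, −78 °C; then 4 (1.5 equiv), DMPU, −78 → −20 °C
Reagents that add atoms: none
Why: Kinetic lactone-enolate alkylation (SN2) anti to the C4 vinyl group gives the trans lactone, and the new centre (future C15) is re-enolised in step 7, so its configuration does not matter.

Step 3
Reactants: 7 prop-2-enal; 8 ethyl (triphenylphosphoranylidene)acetate
Product: 10 ethyl (2Z)-2-iodopenta-2,4-dienoate, via iodo ylide 9 (not isolated)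
Conditions: N-iodosuccinimide (1.05 equiv), CH2Cl2, −20 °C; then 7, −20 °C → rt
Reagents that add atoms: N-iodosuccinimide, O=C1CCC(=O)N1I
Why: Wittig olefination with the α-iodo stabilised ylide made in situ places the ester trans to the vinyl group, i.e. iodine cis to vinyl (Z), which later fixes the C10=C11 geometry.

Step 4
Reactants: 10 ethyl (2Z)-2-iodopenta-2,4-dienoate
Product: 11 (2Z)-2-iodopenta-2,4-dien-1-ol
Conditions: iBu2AlH (2.2 equiv), CH2Cl2, −78 °C; Rochelle-salt work-up
Reagents that add atoms: none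
Why: Low-temperature 1,2-reduction of the conjugated ester by the aluminium hydride leaves the C–I bond and the diene untouched and gives the allylic alcohol needed for directed epoxidation.

Step 5
Reactants: 6 (3S,4S)-4-ethenyl-3-(4-methylpent-3-en-1-yl)oxan-2-one; 11 (2Z)-2-iodopenta-2,4-dien-1-ol
Product: 13 (3S,4R)-4-[(3E)-3-(hydroxymethyl)hexa-3,5-dien-1-yl]-3-(4-methylpent-3-en-1-yl)oxan-2-one, via alkylborane 12 (not isolated)
Conditions: 9-BBN (1.05 equiv B–H), THF, 0 °C → rt; then 11, Pd(dppf)Cl2 (5 mol %), AsPh3, Cs2CO3, DMF/H2O, rt; mildly acidic work-up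
Reagents that add atoms: none
Why: Anti-Markovnikov hydroboration of the only monosubstituted alkene followed by B-alkyl Suzuki–Miyaura coupling, which retains the alkenyl iodide geometry and so gives the dienol with C9 cis to C12 (3E; the descriptor changes only because of priorities).

Step 6
Reactants: 13 (3S,4R)-4-[(3E)-3-(hydroxymethyl)hexa-3,5-dien-1-yl]-3-(4-methylpent-3-en-1-yl)oxan-2-one
Product: 14 (3S,4R)-4-{2-[(2R,3R)-3-ethenyl-2-(hydroxymethyl)oxiran-2-yl]ethyl}-3-(4-methylpent-3-en-1-yl)oxan-2-one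
Conditions: Ti(OiPr)4 (10 mol %), D-(−)-diethyl tartrate (12 mol %), tBuOOH (2 equiv), 4 Å sieves, CH2Cl2, −20 °C
Reagents that add atoms: tert-butyl hydroperoxide, CC(C)(C)OO
Why: Sharpless asymmetric epoxidation is hydroxyl-directed, hence selective for the allylic alkene over the vinyl and side-chain alkenes, and the D-(−)-tartrate catalyst delivers oxygen to the face giving the (2R,3R)-oxirane, which creates the C11–O bond of the target and the C10 centre that is inverted in step 7.

Step 7
Reactants: 14 (3S,4R)-4-{2-[(2R,3R)-3-ethenyl-2-(hydroxymethyl)oxiran-2-yl]ethyl}-3-(4-methylpent-3-en-1-yl)oxan-2-one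
Product: 17 9-ethenyl-5-hydroxy-8-(2-hydroxyethyl)-1-(4-methylpent-3-en-1-yl)-3-oxabicyclo[3.3.1]nonan-2-one (C1 and C18 β; C16, 11-OH and vinyl α), via dilithium alkoxide enolate 15 (not isolated), via cis-fused lactone diol 16 (not isolated)
Conditions: LiN(iPr)2 (2.2 equiv), THF, −78 → 25 °C, 0.02 M; aq NH4Cl; then 1,5,7-triazabicyclo[4.4.0]dec-5-ene (TBD, 10 mol %), PhMe, 60 °C
Reagents that add atoms: none
Why: Intramolecular enolate–epoxide alkylation (six-membered ring, SN2 with inversion at allylic C10, attack at fully substituted C11 being impossible) on a lactone enolate that can only close cis-fused, so C15 forms with its carbonyl carbon cis to C1 while the chair transition state with the oxirane oxygen anti to the incoming carbon puts C18 syn-axial to the carbonyl and the vinyl group axial and anti; the C18 alkoxide then takes over the acyl group (translactonisation) to give the less strained bridged lactone and free the C2 hydroxyl.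

Step 8
Reactants: 17 9-ethenyl-5-hydroxy-8-(2-hydroxyethyl)-1-(4-methylpent-3-en-1-yl)-3-oxabicyclo[3.3.1]nonan-2-one
Product: 18 2-[9-ethenyl-5-hydroxy-1-(4-methylpent-3-en-1-yl)-2-oxo-3-oxabicyclo[3.3.1]nonan-8-yl]acetaldehyde
Conditions: Dess–Martin periodinane (1.3 equiv), CH2Cl2, 0 °C → rt
Reagents that add atoms: none
Why: Dess–Martin oxidation of the only primary alcohol, the tertiary C11 hydroxyl and the lactone being inert.

Step 9
Reactants: 18 2-[9-ethenyl-5-hydroxy-1-(4-methylpent-3-en-1-yl)-2-oxo-3-oxabicyclo[3.3.1]nonan-8-yl]acetaldehyde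
Product: 19 9-ethenyl-5-hydroxy-8-[(2Z)-3-iodobut-2-en-1-yl]-1-(4-methylpent-3-en-1-yl)-3-oxabicyclo[3.3.1]nonan-2-one
Conditions: EtPPh3I, nBuLi, THF, 0 °C; I2, −78 °C; NaN(SiMe3)2, −78 °C; then 18, −78 → −20 °C
Reagents that add atoms: ethyltriphenylphosphonium iodide, CC[P+](c1ccccc1)(c1ccccc1)c1ccccc1.[I-]; iodine, II
Why: Wittig olefination with the α-iodo ylide Ph3P=C(I)CH3 (Stork–Zhao type) gives the (Z)-2-iodoalk-2-ene, chain cis to iodine, under kinetic control.

Step 10
Reactants: 19 9-ethenyl-5-hydroxy-8-[(2Z)-3-iodobut-2-en-1-yl]-1-(4-methylpent-3-en-1-yl)-3-oxabicyclo[3.3.1]nonan-2-one; 20 3,3-diethoxyprop-1-ene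
Product: 23 (4Z)-6-[9-ethenyl-5-hydroxy-1-(4-methylpent-3-en-1-yl)-2-oxo-3-oxabicyclo[3.3.1]nonan-8-yl]-4-methylhex-4-enal, via alkylborane 21 (not isolated), via diethyl acetal 22 (not isolated)
Conditions: 20 (1.5 equiv), 9-BBN (1.4 equiv B–H), THF, rt; then 19, Pd(dppf)Cl2 (5 mol %), AsPh3, Cs2CO3, DMF/H2O, rt; work-up 1 M HCl/THF, 0 °C
Reagents that add atoms: water, O
Why: B-alkyl Suzuki–Miyaura coupling with retention gives the first Z-trisubstituted ring alkene (C1 cis to C4), the borane being fully formed beforehand so that the C10 vinyl group is not hydroborated, and the acidic work-up hydrolyses the acetal to the C6 aldehyde.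

Step 11
Reactants: 23 (4Z)-6-[9-ethenyl-5-hydroxy-1-(4-methylpent-3-en-1-yl)-2-oxo-3-oxabicyclo[3.3.1]nonan-8-yl]-4-methylhex-4-enal
Product: 24 9-ethenyl-5-hydroxy-8-[(2Z,6Z)-7-iodo-3-methylocta-2,6-dien-1-yl]-1-(4-methylpent-3-en-1-yl)-3-oxabicyclo[3.3.1]nonan-2-one
Conditions: EtPPh3I, nBuLi, THF, 0 °C; I2, −78 °C; NaN(SiMe3)2, −78 °C; then 23, −78 → −20 °C
Reagents that add atoms: ethyltriphenylphosphonium iodide, CC[P+](c1ccccc1)(c1ccccc1)c1ccccc1.[I-]; iodine, II
Why: Second α-iodoethylidene Wittig olefination (Stork–Zhao type) with the same kinetic Z selectivity installs the C6=C7 alkenyl iodide with C5 cis to iodine.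

Step 12
Reactants: 24 9-ethenyl-5-hydroxy-8-[(2Z,6Z)-7-iodo-3-methylocta-2,6-dien-1-yl]-1-(4-methylpent-3-en-1-yl)-3-oxabicyclo[3.3.1]nonan-2-one
Product: 26 macrocyclic bridged hydroxy lactone (2Z,6Z; 11-hydroxy; C15 carbonyl lactonised onto O–C18), via alkylborane 25 (not isolated)
Conditions: 9-BBN (3 equiv), THF, rt → 40 °C; then slow addition to Pd(dppf)Cl2 (20 mol %), AsPh3, Cs2CO3, THF/DMF/H2O, 50 °C, 1 mM
Reagents that add atoms: none
Why: Hydroboration of the only monosubstituted alkene and intramolecular B-alkyl Suzuki–Miyaura coupling at high dilution close the 12-membered ring through C7–C8 with retention, giving the second Z alkene (C5 cis to C8) while the bridged lactone holds C9 axial and C1 equatorial, i.e. trans.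

Step 13
Reactants: 26 macrocyclic bridged hydroxy lactone
Product: 29 target epoxy acid (2Z,6Z,10R,11S,14R,15S), via potassium alkoxide 27 (not isolated), via potassium epoxy carboxylate 28 (not isolated)
Conditions: KH (1.3 equiv), 18-crown-6 (1.3 equiv), THF, 0 → 50 °C, 0.01 M; then cold aq KH2PO4 (pH about 5)
Reagents that add atoms: none
Why: Proposed new method: the naked tertiary C11 alkoxide is held anti-periplanar to the C18–O(acyl) bond of the bridged lactone and, being trans to the carbonyl, cannot transacylate, so its only intramolecular path is a 3-exo-tet displacement at C18 with the carboxylate as leaving group, which closes the spiro-oxirane with retention at C11 (O α, CH2 β) and unveils the acid, driven in an aprotic medium by turning an alkoxide into a carboxylate and releasing the bridge; the closest known reactions are Williamson-type epoxide closure of β-hydroxy sulfonates or halohydrins and O-alkyl (BAL2) cleavage of esters by strong nucleophiles.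

**Compound list**
1 | 5,6-dihydro-2H-pyran-2-one | O=C1C=CCCO1 | starting material
2 | potassium ethenyltrifluoroborate | C=C[B-](F)(F)F.[K+] | starting material
3 | (4R)-4-ethenyloxan-2-one | O=C1C[C@H](C=C)CCO1 | intermediate
4 | 5-bromo-2-methylpent-2-ene | CC(C)=CCCBr | starting material
5 | lithium enolate of 3 | [Li+].[O-]C1=C[C@H](C=C)CCO1 | intermediate (not isolated)
6 | (3S,4S)-4-ethenyl-3-(4-methylpent-3-en-1-yl)oxan-2-one (3,4-trans) | O=C1[C@@H](CCC=C(C)C)[C@H](C=C)CCO1 | intermediate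
7 | prop-2-enal (acrolein) | C=CC=O | starting material
8 | ethyl (triphenylphosphoranylidene)acetate | CCOC(=O)C=P(c1ccccc1)(c1ccccc1)c1ccccc1 | starting material
9 | ethyl iodo(triphenylphosphoranylidene)acetate | CCOC(=O)C(I)=P(c1ccccc1)(c1ccccc1)c1ccccc1 | intermediate (not isolated)
10 | ethyl (2Z)-2-iodopenta-2,4-dienoate | CCOC(=O)/C(I)=C/C=C | intermediate
11 | (2Z)-2-iodopenta-2,4-dien-1-ol | OC/C(I)=C/C=C | intermediate
12 | 9-{2-[(3S,4R)-3-(4-methylpent-3-en-1-yl)-2-oxooxan-4-yl]ethyl}-9-borabicyclo[3.3.1]nonane | O=C1[C@@H](CCC=C(C)C)[C@H](CCB2C3CCCC2CCC3)CCO1 | intermediate (not isolated)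
13 | (3S,4R)-4-[(3E)-3-(hydroxymethyl)hexa-3,5-dien-1-yl]-3-(4-methylpent-3-en-1-yl)oxan-2-one | O=C1[C@@H](CCC=C(C)C)[C@H](CC/C(CO)=C\C=C)CCO1 | intermediate
14 | (3S,4R)-4-{2-[(2R,3R)-3-ethenyl-2-(hydroxymethyl)oxiran-2-yl]ethyl}-3-(4-methylpent-3-en-1-yl)oxan-2-one | O=C1[C@@H](CCC=C(C)C)[C@H](CC[C@]2(CO)O[C@@H]2C=C)CCO1 | intermediate
15 | dilithium alkoxide enolate of 14 | [Li+].[Li+].[O-]C1=C(CCC=C(C)C)[C@H](CC[C@]2(C[O-])O[C@@H]2C=C)CCO1 | intermediate (not isolated)
16 | cis-fused lactone diol: 8-ethenyl-7-hydroxy-7-(hydroxymethyl)-8a-(4-methylpent-3-en-1-yl)octahydro-1H-isochromen-1-one (ring fusion cis; C18 β; 11-OH and vinyl α; present as its lithium alkoxide, neutral form shown) | CC(C)=CCC[C@]1(C(=O)OCC2)[C@@H]2CC[C@@](O)(CO)[C@@H]1C=C | intermediate (not isolated)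
17 | 9-ethenyl-5-hydroxy-8-(2-hydroxyethyl)-1-(4-methylpent-3-en-1-yl)-3-oxabicyclo[3.3.1]nonan-2-one (vinyl anti to the O3 bridge; hydroxyethyl equatorial, on the bridge face) | CC(C)=CCC[C@]1(C2=O)[C@@H](CCO)CC[C@@](O)(CO2)[C@@H]1C=C | intermediate
18 | 2-[9-ethenyl-5-hydroxy-1-(4-methylpent-3-en-1-yl)-2-oxo-3-oxabicyclo[3.3.1]nonan-8-yl]acetaldehyde | CC(C)=CCC[C@]1(C2=O)[C@@H](CC=O)CC[C@@](O)(CO2)[C@@H]1C=C | intermediate
19 | 9-ethenyl-5-hydroxy-8-[(2Z)-3-iodobut-2-en-1-yl]-1-(4-methylpent-3-en-1-yl)-3-oxabicyclo[3.3.1]nonan-2-one | CC(C)=CCC[C@]1(C2=O)[C@@H](C/C=C(/C)I)CC[C@@](O)(CO2)[C@@H]1C=C | intermediate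
20 | 3,3-diethoxyprop-1-ene (acrolein diethyl acetal) | C=CC(OCC)OCC | starting material
21 | 9-(3,3-diethoxypropyl)-9-borabicyclo[3.3.1]nonane | CCOC(CCB1C2CCCC1CCC2)OCC | intermediate (not isolated)
22 | 8-[(2Z)-6,6-diethoxy-3-methylhex-2-en-1-yl]-9-ethenyl-5-hydroxy-1-(4-methylpent-3-en-1-yl)-3-oxabicyclo[3.3.1]nonan-2-one | CC(C)=CCC[C@]1(C2=O)[C@@H](C/C=C(/C)CCC(OCC)OCC)CC[C@@](O)(CO2)[C@@H]1C=C | intermediate (not isolated)
23 | (4Z)-6-[9-ethenyl-5-hydroxy-1-(4-methylpent-3-en-1-yl)-2-oxo-3-oxabicyclo[3.3.1]nonan-8-yl]-4-methylhex-4-enal | CC(C)=CCC[C@]1(C2=O)[C@@H](C/C=C(/C)CCC=O)CC[C@@](O)(CO2)[C@@H]1C=C | intermediate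
24 | 9-ethenyl-5-hydroxy-8-[(2Z,6Z)-7-iodo-3-methylocta-2,6-dien-1-yl]-1-(4-methylpent-3-en-1-yl)-3-oxabicyclo[3.3.1]nonan-2-one | CC(C)=CCC[C@]1(C2=O)[C@@H](C/C=C(/C)CC/C=C(/C)I)CC[C@@](O)(CO2)[C@@H]1C=C | intermediate
25 | 9-BBN adduct of the C10 vinyl group of 24 | CC(C)=CCC[C@]1(C2=O)[C@@H](C/C=C(/C)CC/C=C(/C)I)CC[C@@](O)(CO2)[C@@H]1CCB3C4CCCC3CCC4 | intermediate (not isolated)
26 | macrocyclic bridged hydroxy lactone (2Z,6Z; 11-OH α; lactone C15–C(=O)–O–C18 on the β face; C1 β, C9 α) | CC(C)=CCC[C@]1(C3=O)[C@H]2C/C=C(/C)CC/C=C(/C)CC[C@H]1[C@@](O)(CC2)CO3 | intermediate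
27 | potassium C11 alkoxide of 26 | [K+].CC(C)=CCC[C@]1(C3=O)[C@H]2C/C=C(/C)CC/C=C(/C)CC[C@H]1[C@@]([O-])(CC2)CO3 | intermediate (not isolated)
28 | potassium salt of the target acid | [K+].CC(C)=CCC[C@]1(C(=O)[O-])[C@H]2C/C=C(/C)CC/C=C(/C)CC[C@H]1[C@@]1(CC2)CO1 | intermediate (not isolated)
29 | CNP0116395.1, (2Z,6Z,10R,11S,14R,15S)-epoxy acid | CC(C)=CCC[C@]1(C(=O)O)[C@H]2C/C=C(/C)CC/C=C(/C)CC[C@H]1[C@@]1(CC2)CO1 | target

**Totals and risks**

Total step count: 13. Longest linear sequence: 11 (steps 1, 2, 5–13); steps 3–4 make fragment 11.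

Steps most likely to fail:

Step 7 (enolate–epoxide cyclisation and acyl shift). A fully substituted lactone enolate must open a hindered oxirane, and the 16/17 equilibrium is only estimated to favour 17. The fallback sets out from 14 and switches from the anionic to a Lewis-acid (Mukaiyama-type) mode. Silylation of the primary hydroxyl (tBuMe2SiCl, imidazole) gives the tert-butyldimethylsilyl ether F1. LiN(iPr)2/Me3SiCl then gives the ketene silyl acetal F2. BF3·OEt2 or Me3SiOTf (CH2Cl2, −78 °C) triggers epoxide-opening cyclisation onto the π-nucleophile, still anti at allylic C10 and still forced cis at the ring fusion, and aqueous work-up gives the silyl-protected cis-fused hydroxy lactone F3. Bu4NF removes the silyl group to give 16, and the same TBD equilibration returns to the route at 17.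

Step 12 (macrocyclisation). The ring is trans-bridged and 12-membered, and the borane/aqueous-base coupling may give oligomers or protodeboronation. The fallback sets out from 24 and replaces the in situ borane by a discrete organozinc. Hydroboration–oxidation (9-BBN; NaBO3·4H2O) gives the primary alcohol F4. I2/PPh3/imidazole gives the primary iodide F5. Zinc insertion (Zn dust, LiCl, THF, rt, which leaves the alkenyl iodide intact) gives the alkylzinc iodide F6. Intramolecular Negishi coupling (Pd(PPh3)4, THF/NMP, high dilution, anhydrous and base-free) returns to the route at 26.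

Step 13 (new alkoxide-to-oxirane closure with carboxylate as leaving group). The carboxylate may be too poor a nucleofuge, or intermolecular acyl transfer may compete. The fallback sets out from 26 and uses known chemistry. LiOH (THF/H2O, 40 °C) opens the lactone to the dihydroxy acid F7, which is kept as its lithium salt and not acidified so that it cannot relactonise. NaH and N-tosylimidazole (THF, 0 °C → rt) sulfonylate the primary alkoxide to the primary tosylate F8, which the adjacent tertiary alkoxide closes at once to the oxirane. Buffered acidification returns to the route at 29.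

**Further compounds**
F1 | step 7 | tert-butyldimethylsilyl ether of 14 | O=C1[C@@H](CCC=C(C)C)[C@H](CC[C@]2(CO[Si](C)(C)C(C)(C)C)O[C@@H]2C=C)CCO1
F2 | step 7 | ketene trimethylsilyl acetal of F1 | C[Si](C)(C)OC1=C(CCC=C(C)C)[C@H](CC[C@]2(CO[Si](C)(C)C(C)(C)C)O[C@@H]2C=C)CCO1
F3 | step 7 | C18 O-silyl ether of cis-fused lactone 16 | CC(C)=CCC[C@]1(C(=O)OCC2)[C@@H]2CC[C@@](O)(CO[Si](C)(C)C(C)(C)C)[C@@H]1C=C
F4 | step 12 | C8 primary alcohol from 24 | CC(C)=CCC[C@]1(C2=O)[C@@H](C/C=C(/C)CC/C=C(/C)I)CC[C@@](O)(CO2)[C@@H]1CCO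
F5 | step 12 | C8 primary iodide | CC(C)=CCC[C@]1(C2=O)[C@@H](C/C=C(/C)CC/C=C(/C)I)CC[C@@](O)(CO2)[C@@H]1CCI
F6 | step 12 | C8 alkylzinc iodide | CC(C)=CCC[C@]1(C2=O)[C@@H](C/C=C(/C)CC/C=C(/C)I)CC[C@@](O)(CO2)[C@@H]1CC[Zn]I
F7 | step 13 | 11,18-dihydroxy acid (handled as lithium salt) | CC(C)=CCC[C@]1(C(=O)O)[C@H]2C/C=C(/C)CC/C=C(/C)CC[C@H]1[C@@](O)(CC2)CO
F8 | step 13 | 18-O-tosyl-11-hydroxy acid | CC(C)=CCC[C@]1(C(=O)O)[C@H]2C/C=C(/C)CC/C=C(/C)CC[C@H]1[C@@](O)(CC2)COS(=O)(=O)c1ccc(C)cc1
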